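The pitfall in this flask was to read a fork once, at the charge, and let that reading stand for the whole run.

starting complex 0.40 M; incoming ligand 2.00 equiv; time 3.0 h

    complex with one exchanged + incoming ligand ⇌ leaving ligand + complex with two exchanged (K1 = 3.2, k1 = 7.1 × 10⁻⁴ M⁻¹ s⁻¹)
    starting complex + incoming ligand ⇌ leaving ligand + complex with one exchanged (K2 = 0.25, k2 = 9.6 × 10⁻⁴ M⁻¹ s⁻¹)
    starting complex + complex with one exchanged → side product (k3 = 0.0010 M⁻¹ s⁻¹)
    complex with two exchanged → over-reaction product (k4 = 0.0014 s⁻¹)

- a species is counted by the starting complex in it: one side product counts as two
- the reaction counts as stopped when no species that holds the starting complex changes by six tenths of a point or more over the second half of the time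
- run time (flask): 3.0 h

* which holds at 3.0 h: what has brought the reaction to rest, or that it has not come to rest (all of the starting complex has reacted / forward and back rates have come level / the incoming ligand has run out first / it is still moving)
* how much over-reaction product there is at 3.0 h, in percent of the starting complex charged

I followed one unit of starting complex to complex with one exchanged. There it either met incoming ligand and went on towards over-reaction product, or met starting complex and fell into side product, taking a second unit with it. With A the rate constant of the second exchange times c(incoming ligand), and B the rate constant of side-product formation times c(starting complex):

fork share = A / (A + two times B)

At the charge, with c(incoming ligand) 0.800 M, this was 41.5%. My first way let the whole charge pass at that share, which gave 41.5% of the charge.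

My second way read the fork where half the charge was consumed. A unit reaching over-reaction product costs two incoming ligand, and a unit in side product costs one half. So:

c(leaving ligand) = 0.225 M, c(incoming ligand) = 0.575 M

That gave 50.5%, the half-way fork share, which I carried on. For the clock I held complex with one exchanged steady:

loss rate of starting complex, per starting complex = forward constant of the first exchange × c(incoming ligand) × (A + two times B) / (back constant × c(leaving ligand) + A + B)

This gave a half-life of 0.634 h at that point. With a quarter left, c(leaving ligand) was 0.377 M and c(incoming ligand) 0.423 M, and the half-life was 1.75 h. Charging each halving at the rate of its end took 2.38 h, less than the run. The time left over ran on at the second half-life, so I committed to 80.4% consumed, and to: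

over-reaction product = 40.6%

The two ways lay close, but that was no check. The first used a share lower than the half-way one on more material than had reacted, and those errors oppose. I trusted the second. The last half-life exceeded half the run, so I expected movement still.

The forecast said it is still moving and 42%, reasoning that “the irreversible drain through the second exchange to over-reaction product keeps pulling material along”; its number stood above mine.

The simulation gave it is still moving and 39.1%, so the forecast held on both. This flask has not come to rest. At 3.00 h, over-reaction product over it plus side product read 51.4%, beside my 50.5%. At 30.0 h, starting complex has gone from 19.0% to 1.28%, side product from 37.1% to 42.6%, and over-reaction product has reached 56.0%, above the 41.5% of my first way. That way was the one that cheated.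

In the neighbour flask with 0.24 M of starting complex, the equivalents are held, so the fork share stays 50.5% while my half-lives stretch by 1.67. That gave 68.5% consumed and 34.6% over-reaction product. The computed result there is 33.3%.

(All constants are invented.)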